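**Retrosynthetic overview**

- The target is reached by acetal cleavage and hydrogenation from an (E)-stilbene, in which the C1–CH=CH–ring B unit stands for the ethane bridge and every free phenol is masked (three benzyl ethers, two methoxymethyl ethers).
- Feature the strategy rests on: in the hexasubstituted ring A, C1 carries the two-carbon link to ring B and lies between C2 and C6, which bear identical 4-hydroxybenzyl groups. This is the ipso/ortho,ortho′ pattern of a Catellani reaction. The C2–CH2, C6–CH2 and C1–vinyl bonds are cut together, back to a C1 iodide, two molecules of 4-benzyloxybenzyl bromide and 3-methoxystyrene.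
- The iodide (C3 OMOM, C4 4-(methoxymethoxy)benzyl, C5 OMe) comes from iododeboronation of a boronate made by sterically directed C–H borylation at C1. The C4 benzyl is put in first, by ortho-lithiation of 3-methoxyphenol methoxymethyl ether between its two oxygens.
- No ring is formed anywhere in the route: ring A, ring B and the three benzyl rings are bought as arenes and only joined.

Key step: step 7

Remark on the chemistry: the phenol of the C4 benzyl is carried as a methoxymethyl ether, not a benzyl ether. The unsubstituted phenyl ring of a benzyl ether has unhindered C–H bonds that would be borylated in step 5, so benzyl ethers enter only with the bromide used in step 7.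

**Route**

Step 1
Reactants: 1 3-methoxyphenol
Product: 2 1-methoxy-3-(methoxymethoxy)benzene
Conditions: NaH, MOMCl, DMF, 0 °C to rt
Reagents that add atoms: chloromethyl methyl ether (MOMCl), COCCl
Why: Williamson-type O-alkylation of the sodium phenoxide with the chloromethyl ether should install the acetal that later directs ortho-lithiation.

Step 2
Reactants: 3 4-hydroxybenzyl alcohol
Product: 4 [4-(methoxymethoxy)phenyl]methanol
Conditions: NaH (1.0 equiv), DMF, 0 °C; MOMCl (1.0 equiv)
Reagents that add atoms: chloromethyl methyl ether (MOMCl), COCCl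
Why: One equivalent of base deprotonates only the phenol, which is far more acidic than the benzylic alcohol, so the Williamson-type O-alkylation should take place at the phenoxide oxygen alone.

Step 3
Reactants: 4 [4-(methoxymethoxy)phenyl]methanol
Product: 5 4-(methoxymethoxy)benzyl bromide
Conditions: CBr4, PPh3, CH2Cl2, 0 °C; used without storage
Reagents that add atoms: carbon tetrabromide, BrC(Br)(Br)Br
Why: Appel reaction, in which bromide displaces the alkoxyphosphonium ion under neutral conditions that leave the acetal untouched.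

Step 4
Reactants: 2 1-methoxy-3-(methoxymethoxy)benzene; 5 4-(methoxymethoxy)benzyl bromide
Product: 7 1-methoxy-3-(methoxymethoxy)-2-[4-(methoxymethoxy)benzyl]benzene, via aryllithium 6 (not isolated)
Conditions: n-BuLi, THF, 0 °C; then CuBr·SMe2 (10 mol%), 5, −78 °C to rt
Reagents that add atoms: none
Why: Directed ortho-metalation removes the proton between the methoxy and methoxymethoxy groups, where both oxygens hold lithium, and the aryl nucleophile (relayed through copper) is benzylated by SN2 displacement of bromide.

Step 5
Reactants: 7 1-methoxy-3-(methoxymethoxy)-2-[4-(methoxymethoxy)benzyl]benzene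
Product: 8 2-{3-methoxy-5-(methoxymethoxy)-4-[4-(methoxymethoxy)benzyl]phenyl}-4,4,5,5-tetramethyl-1,3,2-dioxaborolane
Conditions: [Ir(OMe)(cod)]2 (1.5 mol%), 4,4′-di-tert-butyl-2,2′-bipyridine (3 mol%), B2pin2 (1.0 equiv), THF, 80 °C
Reagents that add atoms: bis(pinacolato)diboron, CC1(C)OB(OC1(C)C)B1OC(C)(C)C(C)(C)O1
Why: Iridium-catalysed C–H borylation is governed by sterics, and the C–H para to the benzyl group is the only aromatic C–H without an ortho substituent, since every C–H of the 4-(methoxymethoxy)benzyl ring has an ortho neighbour.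

Step 6
Reactants: 8 2-{3-methoxy-5-(methoxymethoxy)-4-[4-(methoxymethoxy)benzyl]phenyl}-4,4,5,5-tetramethyl-1,3,2-dioxaborolane
Product: 9 5-iodo-1-methoxy-3-(methoxymethoxy)-2-[4-(methoxymethoxy)benzyl]benzene
Conditions: CuI (10 mol%), 1,10-phenanthroline (20 mol%), KI (1.5 equiv), MeOH–H2O (4:1), air, 80 °C
Reagents that add atoms: potassium iodide, [K+].[I-]
Why: Copper-catalysed iododeboronation runs through boron-to-copper transmetalation, so iodine should enter only at the carbon that carried boron and not at the oxygen-activated positions that an electrophilic iodine source would attack.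

Step 7
Reactants: 9 5-iodo-1-methoxy-3-(methoxymethoxy)-2-[4-(methoxymethoxy)benzyl]benzene; 10 4-benzyloxybenzyl bromide; 11 3-methoxystyrene
Product: 12 (E)-1-[2-(3-methoxyphenyl)vinyl]-2,6-bis[4-(benzyloxy)benzyl]-5-methoxy-3-(methoxymethoxy)-4-[4-(methoxymethoxy)benzyl]benzene
Conditions: Pd(OAc)2 (10 mol%), P(2-furyl)3 (22 mol%), norbornene (2 equiv), Cs2CO3 (5 equiv), 10 (2.5 equiv), 11 (1.5 equiv), MeCN, 90 °C
Reagents that add atoms: none
Why: Catellani reaction (palladium/norbornene cooperative catalysis): oxidative addition of the C1–I bond of 9 to zerovalent palladium is followed by syn carbopalladation of norbornene, and the resulting alkylpalladium, which has no accessible β-hydrogen, metalates C2–H to give a five-membered aryl–norbornyl palladacycle; bromide 10 adds to give a tetravalent palladium species, reductive elimination forms the C2–CH2 bond, and the same sequence repeats at C6. Once C1 is flanked by two benzyl groups, steric strain drives β-carbon elimination of norbornene, and the 2,6-disubstituted aryl divalent palladium species that is released undergoes Mizoroki–Heck insertion and β-hydride elimination with styrene 11 to form the C1–vinyl bond. The closest known reaction type is the ortho,ortho′-dialkylation of ortho-unsubstituted aryl iodides with primary alkyl halides terminated by a Heck reaction; here the electrophile is benzylic and each ortho C–H lies next to an alkoxy group, which extends that scope. No ring is closed and no stereocentre is set; the (E) geometry follows from syn insertion and syn β-hydride elimination and is erased in step 8. The selectivity needed is complete double benzylation before vinylation, and the substrate enforces it because norbornene is expelled only when both positions next to C1 are substituted, while bromide 10 has no β-hydrogen and cannot be lost by elimination. The excess of 11 should trap the released arylpalladium intermolecularly before it can cyclise onto a neighbouring benzyl ring.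

Step 8
Reactants: 12 (E)-1-[2-(3-methoxyphenyl)vinyl]-2,6-bis[4-(benzyloxy)benzyl]-5-methoxy-3-(methoxymethoxy)-4-[4-(methoxymethoxy)benzyl]benzene
Product: 13 1-[2-(3-methoxyphenyl)ethyl]-2,6-bis(4-hydroxybenzyl)-5-methoxy-3-(methoxymethoxy)-4-[4-(methoxymethoxy)benzyl]benzene
Conditions: H2 (1 atm), 10% Pd/C, EtOAc–MeOH, rt
Reagents that add atoms: none
Why: Heterogeneous catalytic hydrogenation should saturate the disubstituted stilbene double bond and hydrogenolyse the three benzyl aryl ethers, while the diarylmethane C–C bonds, the methyl ethers and the acetals are inert under neutral conditions.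

Step 9
Reactants: 13 1-[2-(3-methoxyphenyl)ethyl]-2,6-bis(4-hydroxybenzyl)-5-methoxy-3-(methoxymethoxy)-4-[4-(methoxymethoxy)benzyl]benzene
Product: 14 2,4,6-tris(4-hydroxybenzyl)-5-methoxy-3-[2-(3-methoxyphenyl)ethyl]phenol
Conditions: HCl (dilute), MeOH, 40 °C
Reagents that add atoms: none
Why: Acid-catalysed acetal cleavage (transacetalisation with methanol) should free the C3 hydroxyl of ring A and the phenol of the C4 benzyl group, while the aryl methyl ethers are stable to dilute acid.

**Compound list**

1 | 3-methoxyphenol | COc1cccc(O)c1 | starting material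
2 | 1-methoxy-3-(methoxymethoxy)benzene | COCOc1cccc(OC)c1 | intermediate
3 | 4-hydroxybenzyl alcohol | OCc1ccc(O)cc1 | starting material
4 | [4-(methoxymethoxy)phenyl]methanol | COCOc1ccc(CO)cc1 | intermediate
5 | 4-(methoxymethoxy)benzyl bromide | COCOc1ccc(CBr)cc1 | intermediate
6 | 2-lithio-1-methoxy-3-(methoxymethoxy)benzene (aryllithium, not isolated) | COCOc1cccc(OC)c1[Li] | intermediate
7 | 1-methoxy-3-(methoxymethoxy)-2-[4-(methoxymethoxy)benzyl]benzene | COCOc1ccc(Cc2c(OC)cccc2OCOC)cc1 | intermediate
8 | 2-{3-methoxy-5-(methoxymethoxy)-4-[4-(methoxymethoxy)benzyl]phenyl}-4,4,5,5-tetramethyl-1,3,2-dioxaborolane | COCOc1ccc(Cc2c(OC)cc(B3OC(C)(C)C(C)(C)O3)cc2OCOC)cc1 | intermediate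
9 | 5-iodo-1-methoxy-3-(methoxymethoxy)-2-[4-(methoxymethoxy)benzyl]benzene | COCOc1ccc(Cc2c(OC)cc(I)cc2OCOC)cc1 | intermediate
10 | 4-benzyloxybenzyl bromide | BrCc1ccc(OCc2ccccc2)cc1 | starting material
11 | 3-methoxystyrene | C=Cc1cccc(OC)c1 | starting material
12 | (E)-1-[2-(3-methoxyphenyl)vinyl]-2,6-bis[4-(benzyloxy)benzyl]-5-methoxy-3-(methoxymethoxy)-4-[4-(methoxymethoxy)benzyl]benzene | COc1cccc(/C=C/c2c(Cc3ccc(OCc4ccccc4)cc3)c(OCOC)c(Cc3ccc(OCOC)cc3)c(OC)c2Cc2ccc(OCc3ccccc3)cc2)c1 | intermediate
13 | 1-[2-(3-methoxyphenyl)ethyl]-2,6-bis(4-hydroxybenzyl)-5-methoxy-3-(methoxymethoxy)-4-[4-(methoxymethoxy)benzyl]benzene | COc1cccc(CCc2c(Cc3ccc(O)cc3)c(OCOC)c(Cc3ccc(OCOC)cc3)c(OC)c2Cc2ccc(O)cc2)c1 | intermediate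
14 | 2,4,6-tris(4-hydroxybenzyl)-5-methoxy-3-[2-(3-methoxyphenyl)ethyl]phenol | COc1cccc(CCc2c(Cc3ccc(O)cc3)c(O)c(Cc3ccc(O)cc3)c(OC)c2Cc2ccc(O)cc2)c1 | target

**Step count and risks**

Total steps: 9. Longest linear sequence: 8 steps (steps 2 to 9, from 4-hydroxybenzyl alcohol).

Steps most likely to fail:

1. Step 7. Palladation of the two ortho C–H bonds, each wedged between the norbornyl-bearing carbon and an alkoxy group, may be slow. The aryl–norbornyl palladium species could then close to a benzocyclobutene, or stop after one benzylation with norbornene retained. Direct oxidative addition of the benzylic bromide to zerovalent palladium, and cyclisation of the dibenzylated arylpalladium onto a benzyl ring, could also drain material. Fallback, from 9 and returning at 13: the two benzyl groups are introduced after the bridge by halogenation and cross-coupling. Iodide 9 undergoes an ordinary Heck reaction with 11 (Pd(OAc)2, P(o-tolyl)3, K2CO3, DMF, 100 °C) to give (E)-1-methoxy-3-(methoxymethoxy)-2-[4-(methoxymethoxy)benzyl]-5-[2-(3-methoxyphenyl)vinyl]benzene F1. Hydrogenation over Pd/C saturates it to 1-methoxy-3-(methoxymethoxy)-2-[4-(methoxymethoxy)benzyl]-5-[2-(3-methoxyphenyl)ethyl]benzene F2. In F2 the two free positions of ring A are each ortho to one oxygen and para to the other, so NBS (2 equiv, MeCN, 0 °C) should brominate them in preference to the anisole-type rings and give 1,5-dibromo-2-methoxy-4-(methoxymethoxy)-3-[4-(methoxymethoxy)benzyl]-6-[2-(3-methoxyphenyl)ethyl]benzene F3. Bromide 10 is converted with zinc dust and LiCl in THF into [4-(benzyloxy)benzyl]zinc bromide F4. Double Negishi coupling of F3 with F4 (Pd(OAc)2, SPhos, THF, 60 °C) gives 1-[2-(3-methoxyphenyl)ethyl]-2,6-bis[4-(benzyloxy)benzyl]-5-methoxy-3-(methoxymethoxy)-4-[4-(methoxymethoxy)benzyl]benzene F5. Hydrogenolysis of F5 over Pd/C gives 13.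

2. Step 4. Lithium–bromine exchange between aryllithium 6 and the electron-rich bromide 5, followed by Wurtz-type homocoupling, and self-alkylation of 5 could consume both partners. Fallback, from 2 and 4 and returning at 7: the C–C bond is made by carbonyl addition instead of alkylation. Alcohol 4 is oxidised with MnO2 in CH2Cl2 to 4-(methoxymethoxy)benzaldehyde F6. Aryllithium 6, generated from 2 as in step 4, adds to F6 at −78 °C to give racemic [2-methoxy-6-(methoxymethoxy)phenyl][4-(methoxymethoxy)phenyl]methanol F7. The doubly benzylic, electron-rich C–O bond of F7 is hydrogenolysed (H2, Pd/C, EtOH, trace AcOH) to give 7.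

3. Step 9. Under acid, the hexasubstituted electron-rich ring could lose or shift a 4-hydroxybenzyl group by ipso-protonation, and the free phenol rings could capture the formaldehyde equivalent released from the acetals. Fallback, from 9 and returning at 14: the acid step is moved to a stage where no polybenzylated phenol is present, and the end game becomes a single hydrogenation. Iodide 9 is treated with HCl in MeOH to give 2-(4-hydroxybenzyl)-5-iodo-3-methoxyphenol F8. Both phenols are benzylated (BnBr, K2CO3, DMF) to give 1-(benzyloxy)-2-[4-(benzyloxy)benzyl]-5-iodo-3-methoxybenzene F9. F9 is submitted to the conditions of step 7 with 10 and 11 to give (E)-1-[2-(3-methoxyphenyl)vinyl]-3-(benzyloxy)-2,4,6-tris[4-(benzyloxy)benzyl]-5-methoxybenzene F10. Hydrogenation of F10 over Pd/C saturates the alkene and cleaves all four benzyl ethers to give 14.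

**Further compounds**

F1 | step 7 | (E)-1-methoxy-3-(methoxymethoxy)-2-[4-(methoxymethoxy)benzyl]-5-[2-(3-methoxyphenyl)vinyl]benzene | COc1cccc(/C=C/c2cc(OC)c(Cc3ccc(OCOC)cc3)c(OCOC)c2)c1
F2 | step 7 | 1-methoxy-3-(methoxymethoxy)-2-[4-(methoxymethoxy)benzyl]-5-[2-(3-methoxyphenyl)ethyl]benzene | COc1cccc(CCc2cc(OC)c(Cc3ccc(OCOC)cc3)c(OCOC)c2)c1
F3 | step 7 | 1,5-dibromo-2-methoxy-4-(methoxymethoxy)-3-[4-(methoxymethoxy)benzyl]-6-[2-(3-methoxyphenyl)ethyl]benzene | COc1cccc(CCc2c(Br)c(OC)c(Cc3ccc(OCOC)cc3)c(OCOC)c2Br)c1
F4 | step 7 | [4-(benzyloxy)benzyl]zinc bromide | Br[Zn]Cc1ccc(OCc2ccccc2)cc1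
F5 | step 7 | 1-[2-(3-methoxyphenyl)ethyl]-2,6-bis[4-(benzyloxy)benzyl]-5-methoxy-3-(methoxymethoxy)-4-[4-(methoxymethoxy)benzyl]benzene | COc1cccc(CCc2c(Cc3ccc(OCc4ccccc4)cc3)c(OCOC)c(Cc3ccc(OCOC)cc3)c(OC)c2Cc2ccc(OCc3ccccc3)cc2)c1
F6 | step 4 | 4-(methoxymethoxy)benzaldehyde | COCOc1ccc(C=O)cc1
F7 | step 4 | [2-methoxy-6-(methoxymethoxy)phenyl][4-(methoxymethoxy)phenyl]methanol (racemic) | COCOc1ccc(C(O)c2c(OC)cccc2OCOC)cc1
F8 | step 9 | 2-(4-hydroxybenzyl)-5-iodo-3-methoxyphenol | COc1cc(I)cc(O)c1Cc1ccc(O)cc1
F9 | step 9 | 1-(benzyloxy)-2-[4-(benzyloxy)benzyl]-5-iodo-3-methoxybenzene | COc1cc(I)cc(OCc2ccccc2)c1Cc1ccc(OCc2ccccc2)cc1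
F10 | step 9 | (E)-1-[2-(3-methoxyphenyl)vinyl]-3-(benzyloxy)-2,4,6-tris[4-(benzyloxy)benzyl]-5-methoxybenzene | COc1cccc(/C=C/c2c(Cc3ccc(OCc4ccccc4)cc3)c(OCc3ccccc3)c(Cc3ccc(OCc4ccccc4)cc3)c(OC)c2Cc2ccc(OCc3ccccc3)cc2)c1
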